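## Structural features

The target is (1R,2S)-1-(6-carboxy-2-oxo-2H-pyran-4-yl)-6,7-dihydroxy-1,2-dihydronaphthalene-2,3-dicarboxylic acid. A catechol benzene ring (ring A, C4a to C8a) is fused to a partly saturated carbocycle (ring B, C1 to C4), and a 2-pyranone-6-carboxylic acid (ring C) is attached through its C4 to C1. The only stereocentres, C1 (pyranone) and C2 (carboxyl), are adjacent and trans, so the C2 hydrogen lies on the same face as the pyranone. C3 carries the second ring-B carboxyl on the C3=C4 double bond, which is conjugated with ring A. The fragile parts are the free catechol (oxidation), the pyranone (opened or substituted by hydroxide, alkoxide and amines), the C1 hydrogen (benzylic and vinylogously α to the lactone carbonyl, hence removable by base), and the dihydronaphthalene itself, which can be dehydrogenated or suffer double-bond migration. The real difficulties are the absolute configuration at C1, a methine between two (hetero)aryl rings that tolerates no base once the pyranone is present, and the C2-C3 bond, which joins two carbons that are both α to a carboxyl group and therefore both donors. The key step exploits exactly this: with C2 at the malonate level and C3 as the α-carbon of an ortho-cinnamate on ring A, one-electron oxidation turns C2 into an electrophilic radical that bonds to C3 and closes ring B.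

## Logic of the disconnections

20 to 19: the two aryl O-CH3 bonds are cut. The catechol is the most oxidation-sensitive function and would not survive trivalent manganese or prolonged hot acid in air, so it is unveiled last. The forward step must cleave ethers without base and without opening the lactone.

19 to 17 (through 18): a carboxyl is added back at C2 and four ester O-CH3 bonds are restored. A geminal diester at C2 makes C2 oxidisable to a radical and blocks dehydrogenation to a naphthalene. The gain is that C2 stops being a stereocentre, and only C1 has to be carried. The forward step must be purely acidic and must deliver the trans C2 epimer, which it can only do under thermodynamic control.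

17 to 16: the C2-C3 bond is cut and ring B opens. Both carbons are donors, so the bond is made by oxidation and not by a polar reaction. The precursor is an open-chain malonate with an ortho-cinnamate and a single stereocentre. The forward step needs 6-endo closure, oxidative termination to the C3=C4 alkene, and a medium that leaves C1 alone.

16 to 14 and 15: the C4-C4a bond (aryl to vinyl) is cut. The acrylate is attached only after the malonate is in place and immediately before the key step, because a cinnamate next to a malonate invites base-induced conjugate closure. The bromine of the commercial aldehyde serves as the latent acrylate. The forward step needs a coupling on a hindered, electron-rich bromide under weakly basic conditions.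

14 to 13: the O-CH3 bond on the oxygen para to C1 is cut. That oxygen must be free for the stereo-defining step and capped before any oxidant or palladium step. The forward methylation must not C-alkylate the malonate or expose C1 to base.

13 to 10 and 11 (through 12): the C1-C2 bond is cut, and C1 is created here. The para hydroxyl makes the benzylic carbon a vinylogous acceptor once the leaving group departs, so a malonate can be added under catalyst control. The demand is slow release of 12 in the presence of the chiral catalyst and good facial discrimination.

10 to 8 (through 9): the C1-S bond and the O-Si bond are cut. The sulfone is a storable source of 12, and the carbinol stereocentre of 8 is irrelevant because it is erased. The forward step needs acid ionisation of a benzylic alcohol that bears an electron-poor ring.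

8 to 7 and 5: the bond between C1 and pyranone C4 is cut. This is the most convergent cut, joining ring A to ring C at the future stereocentre. The organometallic reagent must tolerate an ester, a lactone and an aryl bromide and must add only to the aldehyde.

7 to 6: the O-Si bond is cut; the phenol is masked only for the organometallic step.

5 back to 1 (through 4, 3 and 2): the ester O-CH3 bond, two C-O bonds at the side-chain carbon and the C4-Br bond are removed in turn. The side chain is oxidised only after the 4-hydroxyl has been exchanged for bromine, and every step avoids alkoxide.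

## Other disconnections considered

Alternative 1: The cut is the lactone O1-C2 bond of ring C, which traces the pyranone back to a free 3,4,5-trihydroxyphenyl ring on C1, as in dimethyl trans-(1R,2S)-6,7-dimethoxy-1-(3,4,5-trihydroxyphenyl)-1,2-dihydronaphthalene-2,3-dicarboxylate A2. In the forward step the pyrogallol ring is oxidised to the ortho-quinone level, a peracid inserts oxygen between two adjacent oxygen-bearing carbons, the ring opens, and the enol hydroxyl closes onto the far carboxyl to give the pyranone acid A1. In its favour, the route follows the likely biogenesis, the local symmetry of the pyrogallol makes both possible cleavages equivalent, and the electrophilic pyranone is absent until late. While ring C is still a plain arene, C1 is not base-labile, so the trans C1/C2 relationship can be set by base equilibration; on this point Alternative 1 is the better plan. Against it, pyrogallols tend to couple to benzotropolones on oxidation, the peracid must spare the electron-rich ring A, and the ring-opened diacid can close to a butenolide instead of the pyranone. The key step also forms no skeletal C-C bond, so the enantioselective construction of A2 is a separate problem of about the same size as the present one. Ring A still needs its methyl ethers removed at the end, so the two plans are equal there. On step economy the alternative is not expected to be shorter, and its key step is mechanistically less predictable than the radical closure of 16.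

Alternative 2: The cut removes three bonds of ring A (C4a-C8a, C5-C6, C7-C8), so both carbocycles go back to an open-chain terminal 1,7-diyne, dimethyl (E)-2-(prop-2-yn-1-ylidene)-3-[1-(6-methoxycarbonyl-2-oxo-2H-pyran-4-yl)prop-2-yn-1-yl]butanedioate A4 (C1 and C2 as in the target), plus bis(pinacolatoboryl)acetylene A5. In the forward step Cp*RuCl(cod) couples the two alkynes of A4 oxidatively to a ruthenacycle (closing ring B), inserts A5 and eliminates reductively to the bis-boronate A3. Both C-B bonds are then oxidised to the catechol. In its favour, one step builds two rings and three bonds, the symmetrical alkyne removes any regiochemical question, and there is no 5-exo versus 6-endo ambiguity. The catechol is also unveiled without BBr3. On these three points it is the better plan. Against it, A4 holds both stereocentres in an open chain, with the C1 hydrogen propargylic as well as vinylogous to the lactone, which invites allene formation and racemisation. Its enyne ester must be geometrically pure, 1,7-diynes close more slowly than 1,6-diynes, and the pyranone and terminal alkynes are themselves partners for the ruthenium. The usual basic peroxide oxidation of the boronates is also hostile to ring C. Overall the key step does more, but its precursor is far harder to make than 16, so the route is expected to be longer and stereochemically less secure.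

Alternative 3: The cut removes O1-C6 and C4-C5 of ring C, tracing the pyranone to a C1-bound propiolic acid, 3-[trans-2,3-bis(methoxycarbonyl)-6,7-dimethoxy-1,2-dihydronaphthalen-1-yl]prop-2-ynoic acid A7, and tert-butyl(dimethyl)(prop-2-yn-1-yloxy)silane A8. In the forward step Ph3PAuNTf2 (monovalent gold) activates A8 for Markovnikov addition of the acid, and the enol ester then attacks the gold-activated ynoate in a 6-endo-dig closure to give the silyloxymethyl pyranone A6. In its favour, ring C is made late in one catalytic, neutral step from two simple alkynes, with the 4,6-pattern fixed by the mechanism. This spares the route the four-step preparation of 5 and never exposes ring C to organometallic reagents; on both points it is the better plan. Against it, A6 has a silyloxymethyl group where the target needs a carboxyl, so desilylation and two oxidations follow the key step with the labile C1 hydrogen present. In A7 that hydrogen is propargylic to an ynoic acid, and the C2 ester carbonyl or ring A may attack the activated ynoate intramolecularly before A8 does. Like the chosen key step, this one sets no stereocentre (the plans are equal there), and ring B with C1 and C2 must still be made by other means. The total step count is therefore not expected to be lower.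

Key step: step 11

Remark on the chemistry: in the target the C2 carboxyl is trans to the pyranone, so the C2 hydrogen must end up syn to it. A proton delivered to C2 from the face opposite the pyranone, the kinetically easier approach, would give the cis acid. Step 12 therefore relies on acid-mediated equilibration at C2 to the more stable trans (pseudo-diaxial) epimer, which avoids the eclipsing of the C2 carboxyl with the C3 carboxyl.

The thiourea pseudoenantiomer used in step 8 is the one that gives the (R) centre. Compounds 8, 9 and 10 are racemic by design.

## Route

Step 1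
Reactants: 1 4-hydroxy-6-methyl-2H-pyran-2-one
Product: 2 4-bromo-6-methyl-2H-pyran-2-one
Conditions: Bu4NBr, P2O5, toluene, 100 °C
Reagents that add atoms: tetrabutylammonium bromide, CCCC[N+](CCCC)(CCCC)CCCC.[Br-]
Why: Dehydrative bromination of a vinylogous acid: P2O5 turns the enol oxygen into a phosphate leaving group and bromide replaces it by addition-elimination at C4, a known transformation of this lactone.

Step 2
Reactants: 2 4-bromo-6-methyl-2H-pyran-2-one
Product: 3 4-bromo-2-oxo-2H-pyran-6-carbaldehyde
Conditions: SeO2, 1,4-dioxane, 160 °C (sealed tube)
Reagents that add atoms: selenium dioxide, O=[Se]=O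
Why: Riley oxidation: the 6-methyl group is the only C-H site activated by the ring enol-ether double bond (ene reaction, [2,3]-shift, loss of selenium), as known for 6-methyl-2-pyranones, and the aldehyde should not be oxidised further in the anhydrous medium.

Step 3
Reactants: 3 4-bromo-2-oxo-2H-pyran-6-carbaldehyde
Product: 4 4-bromo-2-oxo-2H-pyran-6-carboxylic acid
Conditions: NaClO2, NaH2PO4, 2-methyl-2-butene, t-BuOH/H2O, 0 °C to rt
Reagents that add atoms: sodium chlorite, [Na+].[O-]Cl=O
Why: Pinnick oxidation: chlorous acid oxidises only the aldehyde in a buffered, weakly acidic medium in which the bromopyranone is safe from nucleophiles, and the alkene scavenges the hypochlorous acid formed.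

Step 4
Reactants: 4 4-bromo-2-oxo-2H-pyran-6-carboxylic acid
Product: 5 methyl 4-bromo-2-oxo-2H-pyran-6-carboxylate
Conditions: TMSCHN2, MeOH/toluene, 0 °C
Reagents that add atoms: trimethylsilyldiazomethane, C[Si](C)(C)C=[N+]=[N-]
Why: Esterification by a diazoalkane is fast and neutral at 0 °C, so no alkoxide or hot acidic methanol meets the 4-bromopyranone, which would otherwise risk substitution at C4.

Step 5
Reactants: 6 6-bromovanillin (2-bromo-4-hydroxy-5-methoxybenzaldehyde)
Product: 7 2-bromo-4-[tert-butyl(dimethyl)silyl]oxy-5-methoxybenzaldehyde
Conditions: TBSCl, imidazole, CH2Cl2, rt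
Reagents that add atoms: tert-butyldimethylsilyl chloride, CC(C)(C)[Si](C)(C)Cl
Why: Standard silylation of an acidic phenol; the mask is needed because a free phenol para to the aldehyde would protonate the organochromium reagent and deactivate the aldehyde.

Step 6
Reactants: 7 2-bromo-4-[tert-butyl(dimethyl)silyl]oxy-5-methoxybenzaldehyde; 5 methyl 4-bromo-2-oxo-2H-pyran-6-carboxylate
Product: 8 methyl 4-[(2-bromo-4-{[tert-butyl(dimethyl)silyl]oxy}-5-methoxyphenyl)(hydroxy)methyl]-2-oxo-2H-pyran-6-carboxylate (racemic)
Conditions: CrCl2 (4 equiv), NiCl2 (2 mol %), DMF, rt
Reagents that add atoms: none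
Why: Nozaki-Hiyama-Kishi coupling: zerovalent nickel inserts into the activated vinylogous acyl C-Br bond of 5 much faster than into the electron-rich aryl bromide of 7, and the alkenylchromium (trivalent chromium) adds only to the aldehyde, tolerating ester, lactone and silyl ether. The carbinol centre is formed racemic on purpose, since step 8 erases it.

Step 7
Reactants: 8 methyl 4-[(2-bromo-4-{[tert-butyl(dimethyl)silyl]oxy}-5-methoxyphenyl)(hydroxy)methyl]-2-oxo-2H-pyran-6-carboxylate
Product: 10 methyl 4-[(2-bromo-4-hydroxy-5-methoxyphenyl)(4-methylbenzenesulfonyl)methyl]-2-oxo-2H-pyran-6-carboxylate (racemic), via hydroxybenzyl alcohol 9 (not isolated)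
Conditions: TBAF, AcOH, THF, 0 °C; then p-TolSO2Na, CF3CO2H, CH2Cl2, rt (solvent exchange)
Reagents that add atoms: sodium 4-methylbenzenesulfinate, Cc1ccc(cc1)S(=O)[O-].[Na+]
Why: Buffered fluoride removes the aryl silyl ether without harming the pyranone; the para-hydroxybenzyl alcohol then ionises under acid with help from the para hydroxyl and is captured at carbon by sulfinic acid (S-alkylation). This gives a storable sulfone of the type commonly used as a quinone methide source.

Step 8
Reactants: 10 methyl 4-[(2-bromo-4-hydroxy-5-methoxyphenyl)(4-methylbenzenesulfonyl)methyl]-2-oxo-2H-pyran-6-carboxylate; 11 dimethyl malonate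
Product: 13 dimethyl 2-[(R)-(2-bromo-4-hydroxy-5-methoxyphenyl)(6-methoxycarbonyl-2-oxo-2H-pyran-4-yl)methyl]propanedioate, via quinone methide 12 (not isolated)
Conditions: 11 (3 equiv), the N-[3,5-bis(trifluoromethyl)phenyl]thiourea of 9-amino-9-deoxy-epi-quinine or 9-amino-9-deoxy-epi-quinidine (10 mol %, whichever leads to the (R) product), aq. K2CO3, toluene/CH2Cl2, 0 °C
Reagents that add atoms: none
Why: Base-induced 1,6-elimination of sulfinate releases the para-quinone methide 12 slowly; it is expected as the isomer with the pyranone turned away from bromine, and it takes up the malonate in an organocatalytic asymmetric 1,6-conjugate addition driven by rearomatisation. The bifunctional catalyst holds the quinone methide carbonyl by thiourea hydrogen bonds and the malonate enolate on its protonated quinuclidine, so attack on one face of the exocyclic carbon sets C1 by catalyst control.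

Step 9
Reactants: 13 dimethyl 2-[(R)-(2-bromo-4-hydroxy-5-methoxyphenyl)(6-methoxycarbonyl-2-oxo-2H-pyran-4-yl)methyl]propanedioate
Product: 14 dimethyl 2-[(R)-(2-bromo-4,5-dimethoxyphenyl)(6-methoxycarbonyl-2-oxo-2H-pyran-4-yl)methyl]propanedioate
Conditions: MeOH, PPh3, DIAD, THF, 0 °C to rt
Reagents that add atoms: methanol, CO
Why: Mitsunobu O-methylation: only the phenol is acidic enough to protonate the betaine, so the hindered, less acidic malonate C-H and the C1 hydrogen stay untouched and no base is present that could C-methylate the malonate. Capping the phenol also closes the retro-1,6-addition path that could erode C1.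

Step 10
Reactants: 14 dimethyl 2-[(R)-(2-bromo-4,5-dimethoxyphenyl)(6-methoxycarbonyl-2-oxo-2H-pyran-4-yl)methyl]propanedioate; 15 methyl acrylate
Product: 16 dimethyl 2-[(R)-{4,5-dimethoxy-2-[(E)-3-methoxy-3-oxoprop-1-en-1-yl]phenyl}(6-methoxycarbonyl-2-oxo-2H-pyran-4-yl)methyl]propanedioate
Conditions: 15 (3 equiv), Pd(P(t-Bu)3)2 (5 mol %), Cy2NMe, 1,4-dioxane, 60 °C
Reagents that add atoms: none
Why: Mizoroki-Heck reaction: the bulky electron-rich phosphine lets zerovalent palladium insert into the hindered, electron-rich aryl bromide at moderate temperature, and syn insertion into the acrylate followed by syn β-hydride elimination gives the E-cinnamate. A hindered amine in a non-polar solvent keeps malonate deprotonation (conjugate closure to an indane) and C1 epimerisation to a minimum.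

Step 11
Reactants: 16 dimethyl 2-[(R)-{4,5-dimethoxy-2-[(E)-3-methoxy-3-oxoprop-1-en-1-yl]phenyl}(6-methoxycarbonyl-2-oxo-2H-pyran-4-yl)methyl]propanedioate
Product: 17 trimethyl (1R)-6,7-dimethoxy-1-(6-methoxycarbonyl-2-oxo-2H-pyran-4-yl)-1H-naphthalene-2,2,3-tricarboxylate
Conditions: Mn(OAc)3·2H2O (2.2 equiv), Cu(OAc)2·H2O (1 equiv), AcOH (degassed), 70 °C
Reagents that add atoms: none
Why: Mn(OAc)3 forms the trivalent manganese enolate of the tertiary malonate (the slow step), and inner-sphere electron transfer gives the electrophilic C2 malonyl radical. The closest known reaction type is the Mn(OAc)3/Cu(OAc)2 oxidative free-radical cyclisation of unsaturated malonates with oxidative termination to an alkene. Ring B closes by 6-endo-trig attack of the C2 radical on C3, the α-carbon of the ortho-cinnamate, which leaves a C4 benzylic radical stabilised by the para methoxy group of ring A. Cu(OAc)2 captures that radical and the organocopper intermediate loses the C3 hydrogen to give the C3=C4 double bond; the monovalent copper formed is reoxidised by Mn(OAc)3. No stereocentre is created: C2 becomes quaternary with two identical esters, C3 and C4 are sp2, and the acidic medium leaves C1 untouched. The selectivity needed is 6-endo over 5-exo; it is favoured by polarity matching (the electrophilic radical prefers the α-carbon and avoids the electron-poor β-carbon), by the benzylic stabilisation of the 6-endo radical, and by the rigid ortho-arene tether, which strains the 5-exo transition state. The quaternary C2 also blocks over-oxidation to a naphthalene, and 17 has no enolisable malonate hydrogen left for the oxidant.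

Step 12
Reactants: 17 trimethyl (1R)-6,7-dimethoxy-1-(6-methoxycarbonyl-2-oxo-2H-pyran-4-yl)-1H-naphthalene-2,2,3-tricarboxylate
Product: 19 (1R,2S)-1-(6-carboxy-2-oxo-2H-pyran-4-yl)-6,7-dimethoxy-1,2-dihydronaphthalene-2,3-dicarboxylic acid, via tetracarboxylic acid 18 (not isolated)
Conditions: 6 M HCl/AcOH (1:1), 105 °C, argon
Reagents that add atoms: water, O
Why: Acid-catalysed ester hydrolysis gives 18, whose geminal diacid loses CO2 through the cyclic transition state of a malonic acid, and the resulting enediol is protonated at C2. The C2 hydrogen (α to a carboxyl and allylic to the styrenic C3=C4) can exchange by reversible enolisation in hot strong acid, whereas C1 has no comparable acid pathway, so the mixture should settle on the trans (2S) epimer under thermodynamic control. The pyranone is the stable ring-closed form in acid.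

Step 13
Reactants: 19 (1R,2S)-1-(6-carboxy-2-oxo-2H-pyran-4-yl)-6,7-dimethoxy-1,2-dihydronaphthalene-2,3-dicarboxylic acid
Product: 20 (1R,2S)-1-(6-carboxy-2-oxo-2H-pyran-4-yl)-6,7-dihydroxy-1,2-dihydronaphthalene-2,3-dicarboxylic acid
Conditions: BBr3 (8 equiv), CH2Cl2, −78 °C to rt; then H2O, 0 °C, argon
Reagents that add atoms: none
Why: Lewis-acid ether cleavage: BBr3 binds each aryl methyl ether and bromide removes the methyl group by SN2; the carboxylic acids return on aqueous work-up. The pyranone has no alkyl-oxygen bond to cleave, and with no base present C1 and C2 should keep their configuration.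

## Compound list

1 | 4-hydroxy-6-methyl-2H-pyran-2-one | Cc1cc(O)cc(=O)o1 | starting material
2 | 4-bromo-6-methyl-2H-pyran-2-one | Cc1cc(Br)cc(=O)o1 | intermediate
3 | 4-bromo-2-oxo-2H-pyran-6-carbaldehyde | O=Cc1cc(Br)cc(=O)o1 | intermediate
4 | 4-bromo-2-oxo-2H-pyran-6-carboxylic acid | OC(=O)c1cc(Br)cc(=O)o1 | intermediate
5 | methyl 4-bromo-2-oxo-2H-pyran-6-carboxylate | COC(=O)c1cc(Br)cc(=O)o1 | intermediate
6 | 6-bromovanillin (2-bromo-4-hydroxy-5-methoxybenzaldehyde) | COc1cc(C=O)c(Br)cc1O | starting material
7 | 2-bromo-4-[tert-butyl(dimethyl)silyl]oxy-5-methoxybenzaldehyde | COc1cc(C=O)c(Br)cc1O[Si](C)(C)C(C)(C)C | intermediate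
8 | methyl 4-[(2-bromo-4-{[tert-butyl(dimethyl)silyl]oxy}-5-methoxyphenyl)(hydroxy)methyl]-2-oxo-2H-pyran-6-carboxylate (racemic) | COC(=O)c1cc(C(O)c2cc(OC)c(O[Si](C)(C)C(C)(C)C)cc2Br)cc(=O)o1 | intermediate
9 | methyl 4-[(2-bromo-4-hydroxy-5-methoxyphenyl)(hydroxy)methyl]-2-oxo-2H-pyran-6-carboxylate (racemic) | COC(=O)c1cc(C(O)c2cc(OC)c(O)cc2Br)cc(=O)o1 | intermediate (not isolated)
10 | methyl 4-[(2-bromo-4-hydroxy-5-methoxyphenyl)(4-methylbenzenesulfonyl)methyl]-2-oxo-2H-pyran-6-carboxylate (racemic) | COC(=O)c1cc(C(c2cc(OC)c(O)cc2Br)S(=O)(=O)c2ccc(C)cc2)cc(=O)o1 | intermediate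
11 | dimethyl malonate | COC(=O)CC(=O)OC | starting material
12 | methyl 4-[(E)-(2-bromo-5-methoxy-4-oxocyclohexa-2,5-dien-1-ylidene)methyl]-2-oxo-2H-pyran-6-carboxylate | COC(=O)c1cc(/C=C2\C=C(OC)C(=O)C=C2Br)cc(=O)o1 | intermediate (not isolated)
13 | dimethyl 2-[(R)-(2-bromo-4-hydroxy-5-methoxyphenyl)(6-methoxycarbonyl-2-oxo-2H-pyran-4-yl)methyl]propanedioate | COc1cc([C@@H](c2cc(C(=O)OC)oc(=O)c2)C(C(=O)OC)C(=O)OC)c(Br)cc1O | intermediate
14 | dimethyl 2-[(R)-(2-bromo-4,5-dimethoxyphenyl)(6-methoxycarbonyl-2-oxo-2H-pyran-4-yl)methyl]propanedioate | COc1cc([C@@H](c2cc(C(=O)OC)oc(=O)c2)C(C(=O)OC)C(=O)OC)c(Br)cc1OC | intermediate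
15 | methyl acrylate | C=CC(=O)OC | starting material
16 | dimethyl 2-[(R)-{4,5-dimethoxy-2-[(E)-3-methoxy-3-oxoprop-1-en-1-yl]phenyl}(6-methoxycarbonyl-2-oxo-2H-pyran-4-yl)methyl]propanedioate | COC(=O)/C=C/c1cc(OC)c(OC)cc1[C@@H](c1cc(C(=O)OC)oc(=O)c1)C(C(=O)OC)C(=O)OC | intermediate
17 | trimethyl (1R)-6,7-dimethoxy-1-(6-methoxycarbonyl-2-oxo-2H-pyran-4-yl)-1H-naphthalene-2,2,3-tricarboxylate | COC(=O)C1=Cc2cc(OC)c(OC)cc2[C@@H](c2cc(C(=O)OC)oc(=O)c2)C1(C(=O)OC)C(=O)OC | intermediate
18 | (1R)-1-(6-carboxy-2-oxo-2H-pyran-4-yl)-6,7-dimethoxy-1H-naphthalene-2,2,3-tricarboxylic acid | O=C(O)C1=Cc2cc(OC)c(OC)cc2[C@@H](c2cc(C(=O)O)oc(=O)c2)C1(C(=O)O)C(=O)O | intermediate (not isolated)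
19 | (1R,2S)-1-(6-carboxy-2-oxo-2H-pyran-4-yl)-6,7-dimethoxy-1,2-dihydronaphthalene-2,3-dicarboxylic acid | O=C(O)C1=Cc2cc(OC)c(OC)cc2[C@@H](c2cc(C(=O)O)oc(=O)c2)[C@@H]1C(=O)O | intermediate
20 | (1R,2S)-1-(6-carboxy-2-oxo-2H-pyran-4-yl)-6,7-dihydroxy-1,2-dihydronaphthalene-2,3-dicarboxylic acid | O=C(O)C1=Cc2cc(O)c(O)cc2[C@@H](c2cc(C(=O)O)oc(=O)c2)[C@@H]1C(=O)O | target

## Step count and least certain steps

Total: 13 steps. Longest linear sequence: 12 steps (1 through 5, then steps 6 to 13).

Step 11 (key step). The most likely failure is 5-exo closure of the C2 radical onto C4, which leads to an indane with an α-ester radical, because both closures are geometrically open to the ortho-arene tether. Slow enolisation of the crowded tertiary malonate would in addition leave time for oxidation of the electron-rich ring. The fallback makes the same C2-C3 bond by an ionic umpolung whose regiochemistry is dictated by the mechanism. It sets out from 14, which is coupled with methyl 3-(tributylstannyl)propiolate in a Stille reaction (Pd(PPh3)4, toluene, 90 °C, no base) to give the ynoate dimethyl 2-[(R)-[4,5-dimethoxy-2-(3-methoxy-3-oxoprop-1-yn-1-yl)phenyl](6-methoxycarbonyl-2-oxo-2H-pyran-4-yl)methyl]propanedioate F1. PPh3 (20 mol %, toluene, 80 °C) then adds to the β-carbon (C4), and the zwitterion deprotonates the malonate. The malonate attacks the α-carbon (C3) of the vinylphosphonium, and proton shift with loss of the phosphine gives the C3=C4 alkene (phosphine-catalysed α-addition to an ynoate). The fallback comes back to the route at 17.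

Step 8. The most likely failure is poor facial selectivity. The quinone methide is unsymmetrical, carries an ortho bromine next to the reacting carbon and is generated in situ, so an uncatalysed background addition at the aqueous interface can compete with the catalyst-bound pathway. The fallback replaces catalytic induction by resolution. From 10, the addition of 11 is run with aq. K2CO3 and no chiral catalyst to give racemic dimethyl 2-[(2-bromo-4-hydroxy-5-methoxyphenyl)(6-methoxycarbonyl-2-oxo-2H-pyran-4-yl)methyl]propanedioate F2. Mitsunobu methylation as in step 9 gives racemic dimethyl 2-[(2-bromo-4,5-dimethoxyphenyl)(6-methoxycarbonyl-2-oxo-2H-pyran-4-yl)methyl]propanedioate F3. Preparative chromatography on a chiral stationary phase then separates the (R) enantiomer from the antipode dimethyl 2-[(S)-(2-bromo-4,5-dimethoxyphenyl)(6-methoxycarbonyl-2-oxo-2H-pyran-4-yl)methyl]propanedioate F4, which is set aside. The fallback comes back to the route at 14.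

Step 12. The most likely failure is slow acyl-oxygen hydrolysis of the two esters on the quaternary C2. The long heating this forces could allow migration of the double bond toward C2=C3 and would make the C2 equilibration harder to control. The fallback cleaves the esters at the methyl carbon instead, where hindrance at the acyl carbon does not matter. From 17, excess BBr3 (CH2Cl2, −78 °C to rt) removes all six O-methyl groups (four ester, two ether) and, after aqueous quench, gives (1R)-1-(6-carboxy-2-oxo-2H-pyran-4-yl)-6,7-dihydroxy-1H-naphthalene-2,2,3-tricarboxylic acid F5. Heating F5 in dilute aqueous HCl at 90 °C under argon brings about decarboxylation and the C2 equilibration. The fallback comes back to the route at 20.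

Step 10. The most likely failure is base-promoted damage during the coupling: conjugate closure of the malonate onto the newly formed cinnamate, or epimerisation at C1, if oxidative addition into the hindered bromide is slow and long heating with amine is needed. The fallback is a base-free Stille coupling of 14 with methyl (E)-3-(tributylstannyl)acrylate (Pd2(dba)3, tri(2-furyl)phosphine, toluene, 90 °C), which transfers the intact E-acrylate unit. It makes no new compound, sets out from 14 and comes back to the route at 16.

Step 2. The most likely failure is thermal degradation of the electron-poor bromopyranone at the temperature the selenium dioxide oxidation needs, with incomplete conversion. The fallback reaches the aldehyde by halogenation and amine-oxide oxidation. From 2, radical bromination (NBS, dibenzoyl peroxide, PhCF3, reflux) gives 4-bromo-6-(bromomethyl)-2H-pyran-2-one F6. N-Methylmorpholine N-oxide (MeCN, rt) then displaces the bromide and the adduct eliminates to the aldehyde. The fallback comes back to the route at 3.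

## Further compounds

F1 | step 11 | dimethyl 2-[(R)-[4,5-dimethoxy-2-(3-methoxy-3-oxoprop-1-yn-1-yl)phenyl](6-methoxycarbonyl-2-oxo-2H-pyran-4-yl)methyl]propanedioate | COC(=O)C#Cc1cc(OC)c(OC)cc1[C@@H](c1cc(C(=O)OC)oc(=O)c1)C(C(=O)OC)C(=O)OC
F2 | step 8 | racemic dimethyl 2-[(2-bromo-4-hydroxy-5-methoxyphenyl)(6-methoxycarbonyl-2-oxo-2H-pyran-4-yl)methyl]propanedioate | COc1cc(C(c2cc(C(=O)OC)oc(=O)c2)C(C(=O)OC)C(=O)OC)c(Br)cc1O
F3 | step 8 | racemic dimethyl 2-[(2-bromo-4,5-dimethoxyphenyl)(6-methoxycarbonyl-2-oxo-2H-pyran-4-yl)methyl]propanedioate | COc1cc(C(c2cc(C(=O)OC)oc(=O)c2)C(C(=O)OC)C(=O)OC)c(Br)cc1OC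
F4 | step 8 | dimethyl 2-[(S)-(2-bromo-4,5-dimethoxyphenyl)(6-methoxycarbonyl-2-oxo-2H-pyran-4-yl)methyl]propanedioate | COc1cc([C@H](c2cc(C(=O)OC)oc(=O)c2)C(C(=O)OC)C(=O)OC)c(Br)cc1OC
F5 | step 12 | (1R)-1-(6-carboxy-2-oxo-2H-pyran-4-yl)-6,7-dihydroxy-1H-naphthalene-2,2,3-tricarboxylic acid | O=C(O)C1=Cc2cc(O)c(O)cc2[C@@H](c2cc(C(=O)O)oc(=O)c2)C1(C(=O)O)C(=O)O
F0 | step 10 | none | none
F6 | step 2 | 4-bromo-6-(bromomethyl)-2H-pyran-2-one | BrCc1cc(Br)cc(=O)o1
A1 | alternative 1 | 4-[(1R,2S)-2,3-bis(methoxycarbonyl)-6,7-dimethoxy-1,2-dihydronaphthalen-1-yl]-2-oxo-2H-pyran-6-carboxylic acid | COC(=O)C1=Cc2cc(OC)c(OC)cc2[C@@H](c2cc(C(=O)O)oc(=O)c2)[C@@H]1C(=O)OC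
A2 | alternative 1 | dimethyl trans-(1R,2S)-6,7-dimethoxy-1-(3,4,5-trihydroxyphenyl)-1,2-dihydronaphthalene-2,3-dicarboxylate | COC(=O)C1=Cc2cc(OC)c(OC)cc2[C@@H](c2cc(O)c(O)c(O)c2)[C@@H]1C(=O)OC
A3 | alternative 2 | dimethyl (1R,2S)-1-(6-methoxycarbonyl-2-oxo-2H-pyran-4-yl)-6,7-bis(4,4,5,5-tetramethyl-1,3,2-dioxaborolan-2-yl)-1,2-dihydronaphthalene-2,3-dicarboxylate | COC(=O)C1=Cc2cc(B3OC(C)(C)C(C)(C)O3)c(B3OC(C)(C)C(C)(C)O3)cc2[C@@H](c2cc(C(=O)OC)oc(=O)c2)[C@@H]1C(=O)OC
A4 | alternative 2 | dimethyl (E)-2-(prop-2-yn-1-ylidene)-3-[1-(6-methoxycarbonyl-2-oxo-2H-pyran-4-yl)prop-2-yn-1-yl]butanedioate (C1 and C2 as in the target) | C#C[C@@H](c1cc(C(=O)OC)oc(=O)c1)[C@H](C(=O)OC)/C(C(=O)OC)=C\C#C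
A5 | alternative 2 | bis(pinacolatoboryl)acetylene | CC1(C)OB(OC1(C)C)C#CB1OC(C)(C)C(C)(C)O1
A6 | alternative 3 | dimethyl (1R,2S)-1-[6-({[tert-butyl(dimethyl)silyl]oxy}methyl)-2-oxo-2H-pyran-4-yl]-6,7-dimethoxy-1,2-dihydronaphthalene-2,3-dicarboxylate | COC(=O)C1=Cc2cc(OC)c(OC)cc2[C@@H](c2cc(CO[Si](C)(C)C(C)(C)C)oc(=O)c2)[C@@H]1C(=O)OC
A7 | alternative 3 | 3-[trans-2,3-bis(methoxycarbonyl)-6,7-dimethoxy-1,2-dihydronaphthalen-1-yl]prop-2-ynoic acid (C1 and C2 as in the target) | COC(=O)C1=Cc2cc(OC)c(OC)cc2[C@@H](C#CC(=O)O)[C@@H]1C(=O)OC
A8 | alternative 3 | tert-butyl(dimethyl)(prop-2-yn-1-yloxy)silane | C#CCO[Si](C)(C)C(C)(C)C
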